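## Retrosynthetic overview

1. Selaginellin A ⇐ racemic tris(methyl ether) triarylcarbinol: global O-demethylation and loss of water turn one anisyl ring into the quinone methide last.
2. Aryl–alkyne bond ⇐ Suzuki–Miyaura coupling of a 3,3-diaryl-2,1-benzoxaborole with a 1-bromoalkyne; the coupling also opens the oxaborole and frees the carbinol.
3. Benzoxaborole ⇐ three-component [2+2+2] cyclotrimerisation of a propynylboronate, a tertiary propargylic alcohol (temporary B–O tether) and acetylene.
4. Propargylic alcohol ⇐ acetylide addition to 4-methoxybenzophenone; boronate ⇐ propynyl Grignard reagent and B(O-i-Pr)3.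
5. Ring order: the phenyl and three anisyl rings are bought; the central benzene ring and the oxaborole ring form together in the cyclotrimerisation; the oxaborole ring is opened in the coupling; the cyclohexadienone ring arises from an anisyl ring in the last step.

Assumption: the target SMILES has no stereocentre and no locked axis, so it is made as the single achiral compound drawn; the carbinol centre carried from 4 to 15 is racemic and is erased in step 6.

## Route

Step 1
Reactants: 1 (4-methoxyphenyl)(phenyl)methanone; 2 1-ethynyl-4-methoxybenzene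
Product: 4 1,3-bis(4-methoxyphenyl)-1-phenylprop-2-yn-1-ol (racemic), via lithium acetylide 3 (not isolated)
Conditions: 2, n-BuLi (1.05 equiv), THF, −78 °C; then 1, −78 °C → rt; H2O
Reagents that add atoms: none
Why: 1,2-addition of a lithium acetylide to a non-enolisable diaryl ketone is fast and clean; the new carbinol centre forms racemic, which is harmless because it becomes sp2 in step 6.

Step 2
Reactants: 5 prop-1-yn-1-ylmagnesium bromide; 6 triisopropyl borate
Product: 8 diisopropyl prop-1-yn-1-ylboronate, via alkynylborate salt 7 (not isolated)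
Conditions: Et2O/THF, −78 °C → rt; then HCl (2 M in Et2O, 1.0 equiv), −78 °C → rt; filtration, distillation under reduced pressure
Reagents that add atoms: none
Why: Alkynylation of a trialkyl borate gives the stable tetracoordinate borate, and one equivalent of anhydrous HCl removes a single isopropoxide to release the alkynylboronic ester (standard alkynylboronate synthesis).

Step 3
Reactants: 4 1,3-bis(4-methoxyphenyl)-1-phenylprop-2-yn-1-ol; 8 diisopropyl prop-1-yn-1-ylboronate; 9 acetylene
Product: 12 3,4-bis(4-methoxyphenyl)-7-methyl-3-phenyl-2,1-benzoxaborol-1(3H)-ol (racemic), via boron-tethered diyne 10 (not isolated), via benzoxaborole isopropyl ester 11 (not isolated)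
Conditions: 4, 8 (1.5 equiv), toluene, rt, then evaporation (removes i-PrOH); Cp*RuCl(cod) (10 mol %), HC≡CH (1 atm), ClCH2CH2Cl, rt → 40 °C; H2O work-up
Reagents that add atoms: water, O
Why: Proposed new method: exchange of one isopropoxy group of 8 by the tertiary alcohol 4 gives the B–O tethered diyne 10, the Cp*RuCl fragment couples its two alkynes oxidatively to a bicyclic ruthenacyclopentadiene, and acetylene inserts before reductive elimination, so the central benzene ring and the oxaborole ring close in one operation with the substitution pattern fixed by the tether and by the symmetry of acetylene (closest known reaction: ruthenium-catalysed boron-tethered [2+2+2] cyclotrimerisation of alkynylboronates, primary or secondary propargylic alcohols and terminal alkynes); the carbinol centre stays racemic.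

Step 4
Reactants: 2 1-ethynyl-4-methoxybenzene
Product: 13 1-(bromoethynyl)-4-methoxybenzene
Conditions: NBS (1.1 equiv), AgNO3 (10 mol %), acetone, rt, dark
Reagents that add atoms: N-bromosuccinimide (NBS), O=C1CCC(=O)N1Br
Why: Silver-catalysed electrophilic bromination of a terminal alkyne proceeds through the silver acetylide and is selective for the C(sp)–H bond over the anisole ring.

Step 5
Reactants: 12 3,4-bis(4-methoxyphenyl)-7-methyl-3-phenyl-2,1-benzoxaborol-1(3H)-ol; 13 1-(bromoethynyl)-4-methoxybenzene
Product: 14 (4-methoxyphenyl){4'-methoxy-3-[(4-methoxyphenyl)ethynyl]-4-methyl-[1,1'-biphenyl]-2-yl}(phenyl)methanol (racemic)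
Conditions: 13 (1.5 equiv), Pd2(dba)3 (2.5 mol %), SPhos (10 mol %), K3PO4 (3 equiv), toluene/H2O (10:1), 60 °C
Reagents that add atoms: none
Why: Suzuki–Miyaura coupling of an arylboron reagent with a 1-bromoalkyne: hydroxide converts the benzoxaborole into the boronate, which transmetalates to the alkynylpalladium bromide formed by oxidative addition to zerovalent palladium, and hydrolysis of the B–O–C link releases the untouched tertiary carbinol.

Step 6
Reactants: 14 (4-methoxyphenyl){4'-methoxy-3-[(4-methoxyphenyl)ethynyl]-4-methyl-[1,1'-biphenyl]-2-yl}(phenyl)methanol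
Product: 16 selaginellin A, via triphenol carbinol 15 (not isolated)
Conditions: BBr3 (6 equiv), CH2Cl2, −78 °C → rt; then H2O, 0 °C
Reagents that add atoms: none
Why: Lewis-acid cleavage of the three aryl methyl ethers followed by spontaneous acid-promoted dehydration of the 4-hydroxytrityl carbinol gives the quinone methide (fuchsone formation), which removes the only stereocentre; the diaryl alkyne is expected to tolerate BBr3 at low temperature.

## Compound list

1 | (4-methoxyphenyl)(phenyl)methanone (4-methoxybenzophenone) | COc1ccc(cc1)C(=O)c1ccccc1 | starting material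
2 | 1-ethynyl-4-methoxybenzene | C#Cc1ccc(OC)cc1 | starting material
3 | lithium (4-methoxyphenyl)ethynide | [Li]C#Cc1ccc(OC)cc1 | intermediate (not isolated)
4 | 1,3-bis(4-methoxyphenyl)-1-phenylprop-2-yn-1-ol, racemic | COc1ccc(cc1)C#CC(O)(c1ccccc1)c1ccc(OC)cc1 | intermediate
5 | prop-1-yn-1-ylmagnesium bromide | CC#C[Mg]Br | starting material
6 | triisopropyl borate | CC(C)OB(OC(C)C)OC(C)C | starting material
7 | bromomagnesium triisopropoxy(prop-1-yn-1-yl)borate | CC#C[B-](OC(C)C)(OC(C)C)OC(C)C.[Mg+]Br | intermediate (not isolated)
8 | diisopropyl prop-1-yn-1-ylboronate | CC#CB(OC(C)C)OC(C)C | intermediate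
9 | acetylene | C#C | starting material
10 | isopropyl 1,3-bis(4-methoxyphenyl)-1-phenylprop-2-yn-1-yl prop-1-yn-1-ylboronate, racemic | CC#CB(OC(C)C)OC(C#Cc1ccc(OC)cc1)(c1ccccc1)c1ccc(OC)cc1 | intermediate (not isolated)
11 | 1-isopropoxy-3,4-bis(4-methoxyphenyl)-7-methyl-3-phenyl-1,3-dihydro-2,1-benzoxaborole, racemic | Cc1ccc(-c2ccc(OC)cc2)c2c1B(OC(C)C)OC2(c1ccccc1)c1ccc(OC)cc1 | intermediate (not isolated)
12 | 3,4-bis(4-methoxyphenyl)-7-methyl-3-phenyl-2,1-benzoxaborol-1(3H)-ol, racemic | Cc1ccc(-c2ccc(OC)cc2)c2c1B(O)OC2(c1ccccc1)c1ccc(OC)cc1 | intermediate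
13 | 1-(bromoethynyl)-4-methoxybenzene | COc1ccc(C#CBr)cc1 | intermediate
14 | (4-methoxyphenyl){4'-methoxy-3-[(4-methoxyphenyl)ethynyl]-4-methyl-[1,1'-biphenyl]-2-yl}(phenyl)methanol, racemic | Cc1ccc(-c2ccc(OC)cc2)c(C(O)(c2ccccc2)c2ccc(OC)cc2)c1C#Cc1ccc(OC)cc1 | intermediate
15 | 2-[hydroxy(4-hydroxyphenyl)(phenyl)methyl]-3-[(4-hydroxyphenyl)ethynyl]-4-methyl-[1,1'-biphenyl]-4'-ol, racemic | Cc1ccc(-c2ccc(O)cc2)c(C(O)(c2ccccc2)c2ccc(O)cc2)c1C#Cc1ccc(O)cc1 | intermediate (not isolated)
16 | selaginellin A, 4-[{4'-hydroxy-3-[(4-hydroxyphenyl)ethynyl]-4-methyl-[1,1'-biphenyl]-2-yl}(phenyl)methylidene]cyclohexa-2,5-dien-1-one | Cc1ccc(-c2ccc(O)cc2)c(C(=C2C=CC(=O)C=C2)c2ccccc2)c1C#Cc1ccc(O)cc1 | target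

## Step count and risk

Total step count: 6. Longest linear sequence: 4 steps (step 1 → step 3 → step 5 → step 6; steps 2 and 4 are one-step branches).

Steps most likely to fail:

**Step 3 (cyclotrimerisation).** The hindered tertiary alcohol may exchange poorly onto boron, the doubly internal diyne may be slow at ruthenium, and acetylene may self-trimerise instead. The fallback sets out from 4 and comes back at 14, replacing the reversible boron tether by a covalent silicon tether. Excess dichlorodimethylsilane is treated with 5 (THF, −78 °C) and distilled to give chloro(dimethyl)(prop-1-yn-1-yl)silane F1. F1 silylates the sodium alkoxide of 4 (NaH, THF, 0 °C → rt) to give the isolable diyne {[1,3-bis(4-methoxyphenyl)-1-phenylprop-2-yn-1-yl]oxy}(dimethyl)(prop-1-yn-1-yl)silane F2. With no exchange equilibrium, F2 can be cyclotrimerised with 9 under Cp*RuCl(cod), RhCl(PPh3)3 or CpCo(CO)2/hν to give 3,4-bis(4-methoxyphenyl)-1,1,7-trimethyl-3-phenyl-1,3-dihydro-2,1-benzoxasilole F3. Fluoride-activated Hiyama–Denmark coupling of F3 with 13 (Pd2(dba)3, TBAF, THF, 50 °C) opens the siloxane and gives 14 after aqueous work-up; this last coupling is itself an extension, since such benzoxasiloles are known to couple with aryl halides rather than bromoalkynes.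

**Step 5 (Suzuki coupling).** Transmetalation at the doubly ortho-substituted boron may be slow, the bromoalkyne may homocouple, and the product alkoxide may cyclise onto the new alkyne. The fallback sets out from 12 and comes back at 14. Ipso-iododeboronation of 12 (I2, K2CO3, MeCN, 60 °C) gives (3-iodo-4'-methoxy-4-methyl-[1,1'-biphenyl]-2-yl)(4-methoxyphenyl)(phenyl)methanol F4. Sonogashira coupling of F4 with 2 (PdCl2(PPh3)2, CuI, Et3N, DMF, 60 °C) gives 14; this costs one more linear step but uses only robust operations.

**Step 6 (BBr3).** HBr addition to the alkyne or cation–alkyne cyclisation may compete. The fallback sets out from 14 and comes back at 16, separating demethylation from dehydration. LiBH(s-Bu)3 (lithium tri-sec-butylborohydride, excess) in THF at reflux cleaves the three methyl ethers by SN2 attack of hydride on the methyl groups, with methane evolved and no acid present. After neutral work-up 15 is isolated and dehydrated to 16 with catalytic AcOH in CH2Cl2 at rt.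

## Further compounds

F1 | step 3 | chloro(dimethyl)(prop-1-yn-1-yl)silane | CC#C[Si](C)(C)Cl
F2 | step 3 | {[1,3-bis(4-methoxyphenyl)-1-phenylprop-2-yn-1-yl]oxy}(dimethyl)(prop-1-yn-1-yl)silane, racemic | CC#C[Si](C)(C)OC(C#Cc1ccc(OC)cc1)(c1ccccc1)c1ccc(OC)cc1
F3 | step 3 | 3,4-bis(4-methoxyphenyl)-1,1,7-trimethyl-3-phenyl-1,3-dihydro-2,1-benzoxasilole, racemic | Cc1ccc(-c2ccc(OC)cc2)c2c1[Si](C)(C)OC2(c1ccccc1)c1ccc(OC)cc1
F4 | step 5 | (3-iodo-4'-methoxy-4-methyl-[1,1'-biphenyl]-2-yl)(4-methoxyphenyl)(phenyl)methanol, racemic | Cc1ccc(-c2ccc(OC)cc2)c(C(O)(c2ccccc2)c2ccc(OC)cc2)c1I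
F0 | step 6 | none | none
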